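**Retrosynthetic overview**
- The target is reached by cleaving both methyl ethers of its bis-methyl ether. The two ring A bromines of that ether (C3 and C5) are put in by a double Sandmeyer bromination of the ring A 3,5-diamine.
- The strategy rests on ring A (C1–OH, C2–O-aryl, C3–Br, C5–Br): its bromines lie ortho and para to the ether oxygen at C2 and meta to the C1 oxygen. Phenol bromination cannot reach these positions, but two nitro groups there activate C2 for metal-free ether formation.
- The diamine comes from the dinitro diaryl ether, made by SNAr of 3,5-dibromo-2-methoxyphenol (ring B, bromines already para and ortho to C6'–O) on 2-chloro-1-methoxy-3,5-dinitrobenzene.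
- The chloride comes from guaiacol (dinitration, then OH to Cl); the phenol comes from 3,5-dibromosalicylaldehyde (O-methylation, Baeyer–Villiger oxidation).
- No ring is formed; both benzene rings are bought.

Key step: step 7

Remark: the target has no stereocentre and no configurationally stable axis, so it is achiral and the route needs no stereocontrol.

**Step 1**
Reactants: 1 guaiacol (2-methoxyphenol)
Product: 2 2-methoxy-4,6-dinitrophenol
Conditions: HNO3 (65%, 2.2 equiv), AcOH, 0 °C → rt
Reagents that add atoms: nitric acid O[N+](=O)[O-]
Why: Electrophilic aromatic nitration in which the free hydroxyl directs to its para (C4) and ortho (C6) positions, so both mononitro isomers should converge on the same 4,6-dinitro compound.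

**Step 2**
Reactants: 2 2-methoxy-4,6-dinitrophenol
Product: 3 2-chloro-1-methoxy-3,5-dinitrobenzene
Conditions: POCl3, DMF (cat.), 90 °C; ice-water quench
Reagents that add atoms: phosphoryl chloride O=P(Cl)(Cl)Cl
Why: Chlorodehydroxylation of a nitro-activated phenol, in which Vilsmeier/phosphoryl activation of the acidic OH is followed by SNAr of chloride at the carbon ortho and para to the nitro groups, as in the conversion of picric acid to picryl chloride.

**Step 3**
Reactants: 4 3,5-dibromosalicylaldehyde (3,5-dibromo-2-hydroxybenzaldehyde)
Product: 5 3,5-dibromo-2-methoxybenzaldehyde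
Conditions: MeI, K2CO3, DMF, rt
Reagents that add atoms: iodomethane CI
Why: Williamson O-methylation of an acidic, chelated phenol whose phenoxide forms readily with carbonate.

**Step 4**
Reactants: 5 3,5-dibromo-2-methoxybenzaldehyde
Product: 7 3,5-dibromo-2-methoxyphenol, via aryl formate 6 (not isolated)
Conditions: mCPBA, CH2Cl2, rt → 40 °C; then K2CO3 (cat.), MeOH, rt
Reagents that add atoms: 3-chloroperoxybenzoic acid OOC(=O)c1cccc(Cl)c1
Why: Baeyer–Villiger (Dakin-type) oxidation in which the ortho-methoxy group should favour aryl over hydride migration in the Criegee intermediate, and the resulting formate is methanolysed to the phenol while the aryl bromides stay inert.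

**Step 5**
Reactants: 3 2-chloro-1-methoxy-3,5-dinitrobenzene; 7 3,5-dibromo-2-methoxyphenol
Product: 8 1,5-dibromo-2-methoxy-3-(2-methoxy-4,6-dinitrophenoxy)benzene
Conditions: K2CO3, dry DMF, rt → 50 °C
Reagents that add atoms: none
Why: SNAr through a Meisenheimer adduct, in which the chloride is the only leaving group ortho and para to both nitro groups, so the hindered phenoxide should displace it without a metal.

**Step 6**
Reactants: 8 1,5-dibromo-2-methoxy-3-(2-methoxy-4,6-dinitrophenoxy)benzene
Product: 9 4-(3,5-dibromo-2-methoxyphenoxy)-5-methoxybenzene-1,3-diamine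
Conditions: Fe powder, AcOH, EtOH/H2O, 70 °C; used at once under N2
Reagents that add atoms: none
Why: Béchamp reduction with iron in acetic acid should reduce both nitro groups while leaving the aryl C–Br bonds intact, which catalytic hydrogenation would endanger.

**Step 7**
Reactants: 9 4-(3,5-dibromo-2-methoxyphenoxy)-5-methoxybenzene-1,3-diamine
Product: 11 1,5-dibromo-2-(3,5-dibromo-2-methoxyphenoxy)-3-methoxybenzene, via bis-diazonium hydrogensulfate 10 (not isolated)
Conditions: NaNO2, conc. H2SO4, then 9 in AcOH added dropwise, 0–10 °C; urea; poured into CuBr, 48% HBr, 60 °C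
Reagents that add atoms: hydrobromic acid Br; copper(I) bromide Br[Cu]; sodium nitrite O=N[O-].[Na+] (its nitrogen enters intermediate 10 only and leaves as N2)
Why: Nitrosylsulfuric acid nitrosates both amino groups in a medium where any free amine is protonated, giving the bis-diazonium salt 10; copper(I) then transfers an electron to each diazonium group, dinitrogen departs and the aryl σ-radical takes bromine from copper(II) bromide, which regenerates copper(I). This is the classical Sandmeyer bromination, and the closest known case is the tetrazotisation and bromination of meta-phenylenediamines. No ring closes and no stereocentre is formed; the C3–Br and C5–Br bonds arise exactly where nitrogen sat, independent of the directing effects of the two oxygens, which would send an electrophile to C4 and C6. The step needs complete double diazotisation without azo coupling at C4 or C6 of unreacted diamine, which inverse addition into excess nitrosylsulfuric acid should secure by keeping free amine scarce. It also needs bromine transfer at C3 to outrun Pschorr-type attack of the C3 radical on C2' of ring B, which a high copper and bromide concentration should ensure. Finally the aryloxy group at C2, flanked ortho and para by diazonium groups, must not be displaced, so the cold diazonium solution should be passed to the copper bromide without delay.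

**Step 8**
Reactants: 11 1,5-dibromo-2-(3,5-dibromo-2-methoxyphenoxy)-3-methoxybenzene
Product: 12 3,5-dibromo-2-(3,5-dibromo-2-hydroxyphenoxy)phenol
Conditions: BBr3 (5 equiv), CH2Cl2, −78 °C → rt; then H2O
Reagents that add atoms: none
Why: Lewis-acid demethylation in which bromide attacks the methyl carbon of each boron-complexed aryl methyl ether, while the diaryl ether and the aryl bromides offer no SN2 site and should survive.

**Compound list**
1 | guaiacol (2-methoxyphenol) | COc1ccccc1O | starting material
2 | 2-methoxy-4,6-dinitrophenol | COc1cc([N+](=O)[O-])cc([N+](=O)[O-])c1O | intermediate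
3 | 2-chloro-1-methoxy-3,5-dinitrobenzene | COc1cc([N+](=O)[O-])cc([N+](=O)[O-])c1Cl | intermediate
4 | 3,5-dibromosalicylaldehyde (3,5-dibromo-2-hydroxybenzaldehyde) | O=Cc1cc(Br)cc(Br)c1O | starting material
5 | 3,5-dibromo-2-methoxybenzaldehyde | COc1c(Br)cc(Br)cc1C=O | intermediate
6 | 3,5-dibromo-2-methoxyphenyl formate | COc1c(Br)cc(Br)cc1OC=O | intermediate
7 | 3,5-dibromo-2-methoxyphenol | COc1c(Br)cc(Br)cc1O | intermediate
8 | 1,5-dibromo-2-methoxy-3-(2-methoxy-4,6-dinitrophenoxy)benzene | COc1cc([N+](=O)[O-])cc([N+](=O)[O-])c1Oc1cc(Br)cc(Br)c1OC | intermediate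
9 | 4-(3,5-dibromo-2-methoxyphenoxy)-5-methoxybenzene-1,3-diamine | COc1cc(N)cc(N)c1Oc1cc(Br)cc(Br)c1OC | intermediate
10 | 4-(3,5-dibromo-2-methoxyphenoxy)-5-methoxybenzene-1,3-bis(diazonium) bis(hydrogensulfate) | COc1cc([N+]#N)cc([N+]#N)c1Oc1cc(Br)cc(Br)c1OC.OS(=O)(=O)[O-].OS(=O)(=O)[O-] | intermediate
11 | 1,5-dibromo-2-(3,5-dibromo-2-methoxyphenoxy)-3-methoxybenzene | COc1cc(Br)cc(Br)c1Oc1cc(Br)cc(Br)c1OC | intermediate
12 | 3,5-dibromo-2-(3,5-dibromo-2-hydroxyphenoxy)phenol | Oc1cc(Br)cc(Br)c1Oc1cc(Br)cc(Br)c1O | target

**Step count**
Total steps: 8. Longest linear sequence: 6 steps (steps 1, 2, 5, 6, 7, 8; the branch through steps 3 and 4 joins at step 5 and is equally long).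

**Steps most likely to fail**

1. Step 7. The double diazotisation may stop halfway and the first diazonium group may couple onto still-free diamine. The C3 radical may close onto C2' of ring B in a Pschorr-type reaction, or the doubly activated aryloxy group may be displaced from C2. The fallback sets out from 8 and comes back at 11, and replaces the two nitrogens one at a time so that no meta-diamine and no bis-diazonium salt ever exists. Zinin reduction of 8 (NaSH, MeOH, reflux) should reduce the nitro group ortho to the aryloxy oxygen and give 2-(3,5-dibromo-2-methoxyphenoxy)-3-methoxy-5-nitroaniline F1. This weakly basic amine is diazotised in nitrosylsulfuric acid to 2-(3,5-dibromo-2-methoxyphenoxy)-3-methoxy-5-nitrobenzenediazonium hydrogensulfate F2, and copper(I) bromide in hydrobromic acid should convert it into 1-bromo-2-(3,5-dibromo-2-methoxyphenoxy)-3-methoxy-5-nitrobenzene F3. Iron in acetic acid then reduces the remaining nitro group to 3-bromo-4-(3,5-dibromo-2-methoxyphenoxy)-5-methoxyaniline F4. A second diazotisation gives 3-bromo-4-(3,5-dibromo-2-methoxyphenoxy)-5-methoxybenzenediazonium hydrogensulfate F5, and a second Sandmeyer bromination gives 11. If the Zinin step reduces the other nitro group first, the same sequence still converges on 11.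

2. Step 2. The phenol may stall at the phosphate ester stage, or the neighbouring methyl ether may be lost under hot acidic chloride. The fallback sets out from 2 and comes back at 3, and separates activation from substitution. Tosyl chloride and triethylamine in CH2Cl2 should give 2-methoxy-4,6-dinitrophenyl 4-methylbenzenesulfonate F6. Lithium chloride in DMF at 80 °C then displaces the sulfonate by SNAr at the nitro-activated carbon and gives 3. Chloride attack at sulfur is unproductive and reversible.

3. Step 1. The electron-rich phenol may be oxidised to quinones and tar before the second nitro group enters, or ipso attack at the methoxy-bearing carbon may occur. The fallback sets out from 1 and comes back at 2, and brings in the first nitrogen under non-oxidising conditions. Nitrosation (NaNO2, dilute H2SO4, 0 °C) should go para to the hydroxyl and give 2-methoxy-4-nitrosophenol F7. Dilute nitric acid oxidises the nitroso group to give 2-methoxy-4-nitrophenol F8. The ring is now deactivated, so a single nitration (HNO3, AcOH, rt) ortho to the hydroxyl should give 2.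

**Further compounds**
F1 | step 7 | 2-(3,5-dibromo-2-methoxyphenoxy)-3-methoxy-5-nitroaniline | COc1cc([N+](=O)[O-])cc(N)c1Oc1cc(Br)cc(Br)c1OC
F2 | step 7 | 2-(3,5-dibromo-2-methoxyphenoxy)-3-methoxy-5-nitrobenzenediazonium hydrogensulfate | COc1cc([N+](=O)[O-])cc([N+]#N)c1Oc1cc(Br)cc(Br)c1OC.OS(=O)(=O)[O-]
F3 | step 7 | 1-bromo-2-(3,5-dibromo-2-methoxyphenoxy)-3-methoxy-5-nitrobenzene | COc1cc([N+](=O)[O-])cc(Br)c1Oc1cc(Br)cc(Br)c1OC
F4 | step 7 | 3-bromo-4-(3,5-dibromo-2-methoxyphenoxy)-5-methoxyaniline | COc1cc(N)cc(Br)c1Oc1cc(Br)cc(Br)c1OC
F5 | step 7 | 3-bromo-4-(3,5-dibromo-2-methoxyphenoxy)-5-methoxybenzenediazonium hydrogensulfate | COc1cc([N+]#N)cc(Br)c1Oc1cc(Br)cc(Br)c1OC.OS(=O)(=O)[O-]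
F6 | step 2 | 2-methoxy-4,6-dinitrophenyl 4-methylbenzenesulfonate | COc1cc([N+](=O)[O-])cc([N+](=O)[O-])c1OS(=O)(=O)c1ccc(C)cc1
F7 | step 1 | 2-methoxy-4-nitrosophenol | COc1cc(N=O)ccc1O
F8 | step 1 | 2-methoxy-4-nitrophenol | COc1cc([N+](=O)[O-])ccc1O
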